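**Plan**
Locants follow the decalin of the target: C1 (ester CH), C2 (hexadecyl), C3, C4 (ester CH), C4a, C5 (ketone), C6 (ester), C7 (hexadecyl), C8, C8a; ring A = C1–C4/C4a/C8a, ring B = C4a–C8a.
Enabling feature: the adjacent cis methines C4a and C8a, flanked by C4 and C1, make ring A the reduced form of a cyclohexa-1,3-diene (C4=C3, C2=C1), which maps onto an (E,Z,E)-triene C4a=C4–C3=C2–C1=C8a.
Cuts, in order: C6=C7 (Knoevenagel, ring B); the C5–O/C4-acyl lactone (oxidation level); C4a–C8a (electrocyclisation, ring A); C2–C1 and C3–C4 (two Suzuki couplings on cis-diborylated 1-octadecyne); C1=C8a and C4=C4a (two bromo-olefinations).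
Forward: fragment A (from dimethyl (R)-malate) and fragment B (from heptadecanoic acid) are joined through the diboryl alkene; ring A closes first, ring B last.
Stereochemistry: C5 of the malate, tied to the C4 carboxyl as a butenolide, steers the ring closure (C4a, C8a) and is later oxidised away; C4 is set by protonation to the cis-fused lactone; C1 by base equilibration while C4 is locked.

Key step: step 14

Assumption: triene 21 is taken to be isolable at 25 °C; should it ring-close during step 13, steps 13 and 14 merge and give the same compound 22 under the same stereocontrol.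

**Step 1**
Reactants: 1 methyl 2-[bis(2,2,2-trifluoroethoxy)phosphoryl]acetate
Product: 2 methyl 2-[bis(2,2,2-trifluoroethoxy)phosphoryl]-2,2-dibromoacetate
Conditions: Br2 (2.2 equiv), aq. NaOH, 0 °C
Reagents that add atoms: bromine, BrBr
Why: α-Halogenation of the doubly stabilised phosphonoacetate carbanion by hypobromite should run through to the gem-dibromide, which avoids the mono/di mixtures of a direct monobromination.

**Step 2**
Reactants: 2 methyl 2-[bis(2,2,2-trifluoroethoxy)phosphoryl]-2,2-dibromoacetate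
Product: 3 methyl 2-[bis(2,2,2-trifluoroethoxy)phosphoryl]-2-bromoacetate (racemic)
Conditions: SnCl2·2H2O (1.0 equiv), EtOH–H2O, 0 °C
Reagents that add atoms: none
Why: SnCl2 should remove one halogen from the activated gem-dihalide by halophilic two-electron reduction and protonation (reductive monodehalogenation), the usual access to α-monohalo phosphonoacetates.

**Step 3**
Reactants: 4 dimethyl (R)-malate
Product: 5 dimethyl (2R)-2-[(tert-butyldimethylsilyl)oxy]butanedioate
Conditions: TBSCl, imidazole, DMF, 25 °C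
Reagents that add atoms: tert-butyldimethylsilyl chloride, CC(C)(C)[Si](C)(C)Cl
Why: Imidazole-promoted silylation of a secondary alcohol is routine and leaves the stereocentre (the future C5) untouched.

**Step 4**
Reactants: 5 dimethyl (2R)-2-[(tert-butyldimethylsilyl)oxy]butanedioate
Product: 6 methyl (3R)-3-[(tert-butyldimethylsilyl)oxy]-4-oxobutanoate
Conditions: i-Bu2AlH (1.05 equiv), CH2Cl2, −78 °C
Reagents that add atoms: none
Why: In this partial ester reduction the ester carbonyl next to the silyloxy group is the more electrophilic one and its aluminium hemiacetal should persist at −78 °C until work-up, so the aldehyde (future C4a) should form without reduction of the remote ester or enolisation of the α-centre.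

**Step 5**
Reactants: 6 methyl (3R)-3-[(tert-butyldimethylsilyl)oxy]-4-oxobutanoate; 3 methyl 2-[bis(2,2,2-trifluoroethoxy)phosphoryl]-2-bromoacetate
Product: 7 dimethyl (2E,4R)-2-bromo-4-[(tert-butyldimethylsilyl)oxy]hex-2-enedioate (fragment A; C5 cis to the C4 ester)
Conditions: 3, KN(SiMe3)2, 18-crown-6, THF, −78 °C; then 6
Reagents that add atoms: none
Why: In this Horner–Wadsworth–Emmons olefination of Still–Gennari type the electron-poor bis(trifluoroethyl) phosphonate eliminates quickly from the kinetic adduct and places the aldehyde residue cis to the ester, which with bromine on the α-carbon is the (E)-bromoenoate that later puts C5 on the outside of the triene.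

**Step 6**
Reactants: 8 heptadecanoic acid; 9 Meldrum's acid (2,2-dimethyl-1,3-dioxane-4,6-dione)
Product: 11 methyl 3-oxononadecanoate, via acyl Meldrum's acid 10 (not isolated)
Conditions: DCC, DMAP, CH2Cl2, 0→25 °C; filter; MeOH, reflux
Reagents that add atoms: methanol, CO
Why: C-Acylation of Meldrum's acid by the carbodiimide-activated acid, then methanolysis through an acyl ketene with loss of acetone and CO2, is the standard two-carbon homologation of an acid to a β-keto ester (it supplies C7, C8 and C8a).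

**Step 7**
Reactants: 11 methyl 3-oxononadecanoate
Product: 12 methyl 2-(2-hexadecyl-1,3-dioxolan-2-yl)acetate
Conditions: HOCH2CH2OH, TsOH·H2O (cat.), toluene, reflux, Dean–Stark
Reagents that add atoms: ethylene glycol, OCCO
Why: Acid-catalysed ketalisation with azeotropic removal of water should mask the future C7 ketone as a dioxolane that withstands hydride, phosphonate anion, palladium catalysis and SmI2.

**Step 8**
Reactants: 12 methyl 2-(2-hexadecyl-1,3-dioxolan-2-yl)acetate
Product: 13 2-(2-hexadecyl-1,3-dioxolan-2-yl)acetaldehyde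
Conditions: i-Bu2AlH (1.1 equiv), CH2Cl2, −78 °C
Reagents that add atoms: none
Why: Partial ester reduction should stop at the aldehyde (future C8a) because the tetrahedral aluminium intermediate, chelated by a ketal oxygen, survives at −78 °C.

**Step 9**
Reactants: 13 2-(2-hexadecyl-1,3-dioxolan-2-yl)acetaldehyde; 3 methyl 2-[bis(2,2,2-trifluoroethoxy)phosphoryl]-2-bromoacetate
Product: 14 methyl (2E)-2-bromo-4-(2-hexadecyl-1,3-dioxolan-2-yl)but-2-enoate (fragment B; C8 cis to the C1 ester)
Conditions: 3, KN(SiMe3)2, 18-crown-6, THF, −78 °C; then 13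
Reagents that add atoms: none
Why: The same Still–Gennari-type Horner–Wadsworth–Emmons olefination as in step 5 should give the (E)-bromoenoate with C8 cis to the ester, and the weakly basic phosphonate anion should not trigger β-elimination of the ketal.

**Step 10**
Reactants: 15 1-octadecyne; 16 bis(pinacolato)diboron
Product: 17 (E)-1,2-bis(4,4,5,5-tetramethyl-1,3,2-dioxaborolan-2-yl)octadec-1-ene (the two boron atoms cis)
Conditions: Pt(PPh3)4 (3 mol %), DMF, 80 °C
Reagents that add atoms: none
Why: Alkyne diboration at zerovalent platinum adds the B–B bond in a syn fashion, which fixes the two boron atoms, and later C4 and C1, on the same side of the C3=C2 bond.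

**Step 11**
Reactants: 17 (E)-1,2-bis(4,4,5,5-tetramethyl-1,3,2-dioxaborolan-2-yl)octadec-1-ene; 7 dimethyl (2E,4R)-2-bromo-4-[(tert-butyldimethylsilyl)oxy]hex-2-enedioate
Product: 18 dimethyl (2Z,4R)-4-[(tert-butyldimethylsilyl)oxy]-2-[(1E)-2-(4,4,5,5-tetramethyl-1,3,2-dioxaborolan-2-yl)octadec-1-en-1-yl]hex-2-enedioate
Conditions: PdCl2(dppf) (5 mol %), K3PO4 (3 equiv), THF–H2O, 40 °C
Reagents that add atoms: none
Why: In this Suzuki–Miyaura coupling the terminal C–B bond of a 1,2-diborylalkene transmetalates faster than the internal one and both partners react with retention, so C3–C4 should form with C4 cis to the remaining boron and C5 still cis to the C4 ester.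

**Step 12**
Reactants: 18 dimethyl (2Z,4R)-4-[(tert-butyldimethylsilyl)oxy]-2-[(1E)-2-(4,4,5,5-tetramethyl-1,3,2-dioxaborolan-2-yl)octadec-1-en-1-yl]hex-2-enedioate
Product: 20 methyl 2-[(2R)-5-oxo-4-[(1E)-2-(4,4,5,5-tetramethyl-1,3,2-dioxaborolan-2-yl)octadec-1-en-1-yl]-2,5-dihydrofuran-2-yl]acetate, via hydroxy ester 19 (not isolated)
Conditions: CSA (0.2 equiv), MeOH, 25 °C
Reagents that add atoms: none
Why: Acidic methanolysis should remove the silyl ether, and the freed hydroxyl, held cis to the C4 ester across C4a=C4, should lactonise at once (5-exo-trig transesterification) to the butenolide that ties C5–O to the C4 carboxyl, while the pinacol boronate tolerates these mild conditions.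

**Step 13**
Reactants: 20 methyl 2-[(2R)-5-oxo-4-[(1E)-2-(4,4,5,5-tetramethyl-1,3,2-dioxaborolan-2-yl)octadec-1-en-1-yl]-2,5-dihydrofuran-2-yl]acetate; 14 methyl (2E)-2-bromo-4-(2-hexadecyl-1,3-dioxolan-2-yl)but-2-enoate
Product: 21 methyl (2Z)-4-(2-hexadecyl-1,3-dioxolan-2-yl)-2-[(1Z)-1-[(5R)-5-(2-methoxy-2-oxoethyl)-2-oxo-2,5-dihydrofuran-3-yl]octadec-1-en-2-yl]but-2-enoate (triene C4a=C4–C3=C2–C1=C8a, C5 and C8 both outside)
Conditions: Pd[P(t-Bu)3]2 (10 mol %), KF (3 equiv), THF–H2O (20:1), 25 °C
Reagents that add atoms: none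
Why: Suzuki–Miyaura coupling of the internal alkenyl boronate with the activated α-bromoenoate under fluoride activation, mild enough for the base-sensitive butenolide, should form C2–C1 with retention at both carbons and so complete the (E,Z,E)-triene at a temperature below that of ring closure.

**Step 14**
Reactants: 21 methyl (2Z)-4-(2-hexadecyl-1,3-dioxolan-2-yl)-2-[(1Z)-1-[(5R)-5-(2-methoxy-2-oxoethyl)-2-oxo-2,5-dihydrofuran-3-yl]octadec-1-en-2-yl]but-2-enoate
Product: 22 methyl (3R,3aS,4R)-6-hexadecyl-4-[(2-hexadecyl-1,3-dioxolan-2-yl)methyl]-3-(2-methoxy-2-oxoethyl)-1-oxo-1,3,3a,4-tetrahydro-2-benzofuran-5-carboxylate (ring A diene C4=C3, C2=C1; H-4a and H-8a cis)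
Conditions: toluene (0.01 M), BHT (cat.), argon, dark, 80 °C
Reagents that add atoms: none
Why: The six π electrons of the hexatriene C4a=C4–C3=C2–C1=C8a reorganise thermally through a boat-like transition state, as in the known closure of (E,Z,E)-trienes to cis-5,6-disubstituted cyclohexa-1,3-dienes, here accelerated by the acceptors on the 2- and 5-positions of the triene (lactone carbonyl on C4, ester on C1). Ring A closes by formation of C4a–C8a in the disrotatory mode, and no other ring is formed. Because both terminal substituents point outward (C5 is held cis to the C4 carbonyl by the butenolide ring, C8 cis to the C1 ester by the olefination of step 9), orbital symmetry places the C5 and C8 branches on the same face, so H-4a and H-8a become cis. The absolute sense at C4a and C8a comes from C5: the only out-of-plane substituent of the flat butenolide is its CH2CO2Me group, so C8a should bond to the opposite face, as reagents generally add anti to the 5-substituent of 2(5H)-furanones, and for the (R)-malate-derived centre this gives the (4aS,8aR) sense of the target. The step needs this torquoselectivity and a clean thermal window; the ring tether supplies the first, and 80 °C should suffice for closure while staying below the range of 1,5-hydrogen shifts in the product.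

**Step 15**
Reactants: 22 methyl (3R,3aS,4R)-6-hexadecyl-4-[(2-hexadecyl-1,3-dioxolan-2-yl)methyl]-3-(2-methoxy-2-oxoethyl)-1-oxo-1,3,3a,4-tetrahydro-2-benzofuran-5-carboxylate
Product: 23 methyl (3R,3aS,4R,5R,7aR)-6-hexadecyl-4-[(2-hexadecyl-1,3-dioxolan-2-yl)methyl]-3-(2-methoxy-2-oxoethyl)-1-oxo-1,3,3a,4,5,7a-hexahydro-2-benzofuran-5-carboxylate (C2=C3 alkene; cis-fused lactone; C1 ester expected cis to the C8 branch, any C1 epimer being 24)
Conditions: SmI2 (2.5 equiv), MeOH (10 equiv), THF, −78 °C
Reagents that add atoms: none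
Why: SmI2 should transfer two electrons to the muconate-like dienyl lactone–ester and methanol should protonate the dienolates at their α-carbons C4 and C1 (dissolving-metal-type 1,4-reduction), leaving the isolated C2=C3 alkene; protonation of C4 on the convex face gives the cis-fused lactone (H-4 cis to H-4a), whereas C1 is expected to be protonated anti to the C8 branch and is corrected in step 16.

**Step 16**
Reactants: 23 methyl (3R,3aS,4R,5R,7aR)-6-hexadecyl-4-[(2-hexadecyl-1,3-dioxolan-2-yl)methyl]-3-(2-methoxy-2-oxoethyl)-1-oxo-1,3,3a,4,5,7a-hexahydro-2-benzofuran-5-carboxylate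
Product: 26 dimethyl 2-hexadecyl-6-[(2-hexadecyl-1,3-dioxolan-2-yl)methyl]-5-[(1E)-3-methoxy-3-oxoprop-1-en-1-yl]cyclohex-2-ene-1,4-dicarboxylate (C4, C4a and C8a substituents mutually cis, C1 ester trans to them; absolute configuration as in 29), via C1-epimerised lactone 24 (not isolated), via ring-opened acid 25 (not isolated)
Conditions: DBU (3 equiv), MeCN, 25→45 °C; then MeI (5 equiv), 0→25 °C
Reagents that add atoms: iodomethane, CI
Why: DBU should reversibly deprotonate C1 (α to an ester and allylic) so that the C1 ester settles trans to the C8 branch and the 1,3-diaxial contact of the all-cis array is relieved, while C4 cannot change because it is held first in the cis-fused lactone and then as a carboxylate; deprotonation at C6 expels the lactone carboxylate from C5 (E1cB elimination of a β-acyloxy ester) and iodomethane then O-alkylates the DBU carboxylate.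

**Step 17**
Reactants: 26 dimethyl 2-hexadecyl-6-[(2-hexadecyl-1,3-dioxolan-2-yl)methyl]-5-[(1E)-3-methoxy-3-oxoprop-1-en-1-yl]cyclohex-2-ene-1,4-dicarboxylate
Product: 28 dimethyl 2-hexadecyl-5-(3-methoxy-3-oxopropanoyl)-6-(2-oxooctadecyl)cyclohex-2-ene-1,4-dicarboxylate (stereochemistry as in 26), via keto enoate 27 (not isolated)
Conditions: Na2PdCl4 (0.2 equiv), t-BuOOH (2 equiv), AcOH–H2O (4:1), 50 °C
Reagents that add atoms: tert-butyl hydroperoxide, CC(C)(C)OO; water, O
Why: Aqueous acetic acid should hydrolyse the dioxolane, and divalent palladium with the hydroperoxide as reoxidant should oxidise the α,β-unsaturated ester regioselectively at its β-carbon C5 (Wacker-type oxidation of an enoate to a β-keto ester), the trisubstituted ring alkene being too hindered to compete.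

**Step 18**
Reactants: 28 dimethyl 2-hexadecyl-5-(3-methoxy-3-oxopropanoyl)-6-(2-oxooctadecyl)cyclohex-2-ene-1,4-dicarboxylate
Product: 29 trimethyl (1S,4R,4aS,8aR)-2,7-dihexadecyl-5-oxo-1,4,4a,5,8,8a-hexahydronaphthalene-1,4,6-tricarboxylate
Conditions: piperidine (0.2 equiv), AcOH (0.2 equiv), 4 Å molecular sieves, toluene, 40 °C
Reagents that add atoms: none
Why: In this intramolecular Knoevenagel condensation the piperidinium acetate buffer should enolise only the 1,3-dicarbonyl carbon C6, which adds to the C7 ketone in a 6-(enolexo)-exo-trig closure of ring B and dehydrates to the tetrasubstituted C6=C7 enone ester, while the buffer is too weak to enolise C1, C4 or C4a, so the four stereocentres should be retained.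

**Compound list**
1 | methyl 2-[bis(2,2,2-trifluoroethoxy)phosphoryl]acetate | COC(=O)CP(=O)(OCC(F)(F)F)OCC(F)(F)F | starting material
2 | methyl 2-[bis(2,2,2-trifluoroethoxy)phosphoryl]-2,2-dibromoacetate | COC(=O)C(Br)(Br)P(=O)(OCC(F)(F)F)OCC(F)(F)F | intermediate
3 | methyl 2-[bis(2,2,2-trifluoroethoxy)phosphoryl]-2-bromoacetate (racemic) | COC(=O)C(Br)P(=O)(OCC(F)(F)F)OCC(F)(F)F | intermediate
4 | dimethyl (R)-malate | COC(=O)C[C@@H](O)C(=O)OC | starting material
5 | dimethyl (2R)-2-[(tert-butyldimethylsilyl)oxy]butanedioate | COC(=O)C[C@@H](O[Si](C)(C)C(C)(C)C)C(=O)OC | intermediate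
6 | methyl (3R)-3-[(tert-butyldimethylsilyl)oxy]-4-oxobutanoate | COC(=O)C[C@@H](O[Si](C)(C)C(C)(C)C)C=O | intermediate
7 | dimethyl (2E,4R)-2-bromo-4-[(tert-butyldimethylsilyl)oxy]hex-2-enedioate | COC(=O)C[C@@H](O[Si](C)(C)C(C)(C)C)/C=C(/Br)C(=O)OC | intermediate
8 | heptadecanoic acid | CCCCCCCCCCCCCCCCC(=O)O | starting material
9 | Meldrum's acid (2,2-dimethyl-1,3-dioxane-4,6-dione) | CC1(C)OC(=O)CC(=O)O1 | starting material
10 | 5-(1-hydroxyheptadecylidene)-2,2-dimethyl-1,3-dioxane-4,6-dione (acyl Meldrum's acid) | CCCCCCCCCCCCCCCCC(O)=C1C(=O)OC(C)(C)OC1=O | intermediate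
11 | methyl 3-oxononadecanoate | CCCCCCCCCCCCCCCCC(=O)CC(=O)OC | intermediate
12 | methyl 2-(2-hexadecyl-1,3-dioxolan-2-yl)acetate | CCCCCCCCCCCCCCCCC1(CC(=O)OC)OCCO1 | intermediate
13 | 2-(2-hexadecyl-1,3-dioxolan-2-yl)acetaldehyde | CCCCCCCCCCCCCCCCC1(CC=O)OCCO1 | intermediate
14 | methyl (2E)-2-bromo-4-(2-hexadecyl-1,3-dioxolan-2-yl)but-2-enoate | COC(=O)/C(Br)=C\CC1(CCCCCCCCCCCCCCCC)OCCO1 | intermediate
15 | 1-octadecyne | CCCCCCCCCCCCCCCCC#C | starting material
16 | bis(pinacolato)diboron | CC1(C)OB(OC1(C)C)B1OC(C)(C)C(C)(C)O1 | starting material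
17 | (E)-1,2-bis(4,4,5,5-tetramethyl-1,3,2-dioxaborolan-2-yl)octadec-1-ene (boron atoms cis) | CCCCCCCCCCCCCCCC/C(B1OC(C)(C)C(C)(C)O1)=C/B1OC(C)(C)C(C)(C)O1 | intermediate
18 | dimethyl (2Z,4R)-4-[(tert-butyldimethylsilyl)oxy]-2-[(1E)-2-(4,4,5,5-tetramethyl-1,3,2-dioxaborolan-2-yl)octadec-1-en-1-yl]hex-2-enedioate | COC(=O)C[C@@H](O[Si](C)(C)C(C)(C)C)/C=C(C(=O)OC)/C=C(CCCCCCCCCCCCCCCC)\B1OC(C)(C)C(C)(C)O1 | intermediate
19 | dimethyl (2Z,4R)-4-hydroxy-2-[(1E)-2-(4,4,5,5-tetramethyl-1,3,2-dioxaborolan-2-yl)octadec-1-en-1-yl]hex-2-enedioate | COC(=O)C[C@@H](O)/C=C(C(=O)OC)/C=C(CCCCCCCCCCCCCCCC)\B1OC(C)(C)C(C)(C)O1 | intermediate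
20 | methyl 2-[(2R)-5-oxo-4-[(1E)-2-(4,4,5,5-tetramethyl-1,3,2-dioxaborolan-2-yl)octadec-1-en-1-yl]-2,5-dihydrofuran-2-yl]acetate | COC(=O)C[C@H]1OC(=O)C(/C=C(CCCCCCCCCCCCCCCC)\B2OC(C)(C)C(C)(C)O2)=C1 | intermediate
21 | methyl (2Z)-4-(2-hexadecyl-1,3-dioxolan-2-yl)-2-[(1Z)-1-[(5R)-5-(2-methoxy-2-oxoethyl)-2-oxo-2,5-dihydrofuran-3-yl]octadec-1-en-2-yl]but-2-enoate | COC(=O)C[C@H]1OC(=O)C(/C=C(CCCCCCCCCCCCCCCC)\C(C(=O)OC)=C\CC2(CCCCCCCCCCCCCCCC)OCCO2)=C1 | intermediate
22 | methyl (3R,3aS,4R)-6-hexadecyl-4-[(2-hexadecyl-1,3-dioxolan-2-yl)methyl]-3-(2-methoxy-2-oxoethyl)-1-oxo-1,3,3a,4-tetrahydro-2-benzofuran-5-carboxylate | COC(=O)C[C@H]1OC(=O)C2=CC(CCCCCCCCCCCCCCCC)=C(C(=O)OC)[C@H](CC3(CCCCCCCCCCCCCCCC)OCCO3)[C@H]12 | intermediate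
23 | methyl (3R,3aS,4R,5R,7aR)-6-hexadecyl-4-[(2-hexadecyl-1,3-dioxolan-2-yl)methyl]-3-(2-methoxy-2-oxoethyl)-1-oxo-1,3,3a,4,5,7a-hexahydro-2-benzofuran-5-carboxylate | COC(=O)C[C@H]1OC(=O)[C@@H]2C=C(CCCCCCCCCCCCCCCC)[C@H](C(=O)OC)[C@H](CC3(CCCCCCCCCCCCCCCC)OCCO3)[C@H]12 | intermediate
24 | methyl (3R,3aS,4R,5S,7aR)-6-hexadecyl-4-[(2-hexadecyl-1,3-dioxolan-2-yl)methyl]-3-(2-methoxy-2-oxoethyl)-1-oxo-1,3,3a,4,5,7a-hexahydro-2-benzofuran-5-carboxylate | COC(=O)C[C@H]1OC(=O)[C@@H]2C=C(CCCCCCCCCCCCCCCC)[C@@H](C(=O)OC)[C@H](CC3(CCCCCCCCCCCCCCCC)OCCO3)[C@H]12 | intermediate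
25 | 3-hexadecyl-5-[(2-hexadecyl-1,3-dioxolan-2-yl)methyl]-4-(methoxycarbonyl)-6-[(1E)-3-methoxy-3-oxoprop-1-en-1-yl]cyclohex-2-ene-1-carboxylic acid (configuration as in 26) | OC(=O)[C@@H]1C=C(CCCCCCCCCCCCCCCC)[C@@H](C(=O)OC)[C@H](CC2(CCCCCCCCCCCCCCCC)OCCO2)[C@@H]1/C=C/C(=O)OC | intermediate
26 | dimethyl 2-hexadecyl-6-[(2-hexadecyl-1,3-dioxolan-2-yl)methyl]-5-[(1E)-3-methoxy-3-oxoprop-1-en-1-yl]cyclohex-2-ene-1,4-dicarboxylate (C4, C4a, C8a substituents cis, C1 ester trans; absolute configuration as in 29) | COC(=O)[C@@H]1C=C(CCCCCCCCCCCCCCCC)[C@@H](C(=O)OC)[C@H](CC2(CCCCCCCCCCCCCCCC)OCCO2)[C@@H]1/C=C/C(=O)OC | intermediate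
27 | dimethyl 2-hexadecyl-5-[(1E)-3-methoxy-3-oxoprop-1-en-1-yl]-6-(2-oxooctadecyl)cyclohex-2-ene-1,4-dicarboxylate (configuration as in 26) | COC(=O)[C@@H]1C=C(CCCCCCCCCCCCCCCC)[C@@H](C(=O)OC)[C@H](CC(=O)CCCCCCCCCCCCCCCC)[C@@H]1/C=C/C(=O)OC | intermediate
28 | dimethyl 2-hexadecyl-5-(3-methoxy-3-oxopropanoyl)-6-(2-oxooctadecyl)cyclohex-2-ene-1,4-dicarboxylate (configuration as in 26) | COC(=O)[C@@H]1C=C(CCCCCCCCCCCCCCCC)[C@@H](C(=O)OC)[C@H](CC(=O)CCCCCCCCCCCCCCCC)[C@@H]1C(=O)CC(=O)OC | intermediate
29 | trimethyl (1S,4R,4aS,8aR)-2,7-dihexadecyl-5-oxo-1,4,4a,5,8,8a-hexahydronaphthalene-1,4,6-tricarboxylate | CCCCCCCCCCCCCCCCC1=C[C@@H](C(=O)OC)[C@H]2C(=O)C(C(=O)OC)=C(CCCCCCCCCCCCCCCC)C[C@H]2[C@@H]1C(=O)OC | target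

**Step count and risks**
Total: 18 steps. Longest linear sequence: 11 steps (4 → 29 through steps 3, 4, 5, 11, 12, 13, 14, 15, 16, 17, 18).

Most likely to fail, in this order:

1. Step 16. The ring-opening elimination is slow, and during it γ-protonation of the C1 or C4 dienolates could move the C2=C3 bond into conjugation, or the freed enoate could deconjugate and erase C4a. The fallback separates epimerisation from lactone opening and replaces elimination by hydrolysis and oxidation. It sets out from 23: brief treatment with catalytic DBU at 0 °C should equilibrate only C1 and give 24 with the lactone intact. One equivalent of LiOH in THF–water at 0 °C should then cleave the lactone, the most electrophilic acyl group, to the lithium salt of the hydroxy acid F1. Without acidification the secondary alcohol is oxidised with TEMPO and NaOCl in a buffered two-phase system to the keto acid F2. TMSCHN2 in toluene–methanol gives the ketal keto triester F3, and aqueous acetic acid removes the dioxolane. The route is rejoined at 28, so step 17 is bypassed as well.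

2. Step 17. Branching at C4a may slow hydroxypalladation of the enoate, so that allylic oxidation of ring A or incomplete conversion takes over. The fallback installs the C5 oxygen by conjugate borylation instead of Wacker chemistry. It sets out from 26: aqueous acetic acid at 50 °C removes the dioxolane to give 27. Copper-catalysed β-borylation (CuCl, NaOt-Bu, Xantphos, bis(pinacolato)diboron, MeOH, THF) should give the β-boryl ester F4 as a C5 epimer mixture. NaBO3·4H2O oxidises the C–B bond to the β-hydroxy ester F5, which is oxidised at once with Dess–Martin periodinane before it can lactonise onto the C4 ester. The route is rejoined at 28.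

3. Step 13. Protodeboronation of the hindered internal alkenyl boronate, or base-induced opening of the butenolide, may outpace transmetalation. The fallback couples before the lactone exists. It sets out from 18, which has no base-labile lactone and therefore tolerates aqueous phosphate: coupling with 14 (Pd(OAc)2, SPhos, K3PO4, THF–H2O, 25 °C) should give the acyclic silyl ether triene F6. F6 is kept cold and treated directly with HF·pyridine in THF at 0 °C, which removes the silyl group and lets the hydroxyl lactonise. The route is rejoined at 21.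

**Further compounds**
F1 | step 16 | 3-hexadecyl-5-[(2-hexadecyl-1,3-dioxolan-2-yl)methyl]-6-[(1R)-1-hydroxy-3-methoxy-3-oxopropyl]-4-(methoxycarbonyl)cyclohex-2-ene-1-carboxylic acid (ring configuration as in 26) | OC(=O)[C@@H]1C=C(CCCCCCCCCCCCCCCC)[C@@H](C(=O)OC)[C@H](CC2(CCCCCCCCCCCCCCCC)OCCO2)[C@@H]1[C@H](O)CC(=O)OC
F2 | step 16 | 3-hexadecyl-5-[(2-hexadecyl-1,3-dioxolan-2-yl)methyl]-4-(methoxycarbonyl)-6-(3-methoxy-3-oxopropanoyl)cyclohex-2-ene-1-carboxylic acid (ring configuration as in 26) | OC(=O)[C@@H]1C=C(CCCCCCCCCCCCCCCC)[C@@H](C(=O)OC)[C@H](CC2(CCCCCCCCCCCCCCCC)OCCO2)[C@@H]1C(=O)CC(=O)OC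
F3 | step 16 | dimethyl 2-hexadecyl-6-[(2-hexadecyl-1,3-dioxolan-2-yl)methyl]-5-(3-methoxy-3-oxopropanoyl)cyclohex-2-ene-1,4-dicarboxylate (ring configuration as in 26) | COC(=O)[C@@H]1C=C(CCCCCCCCCCCCCCCC)[C@@H](C(=O)OC)[C@H](CC2(CCCCCCCCCCCCCCCC)OCCO2)[C@@H]1C(=O)CC(=O)OC
F4 | step 17 | dimethyl 2-hexadecyl-5-[3-methoxy-3-oxo-1-(4,4,5,5-tetramethyl-1,3,2-dioxaborolan-2-yl)propyl]-6-(2-oxooctadecyl)cyclohex-2-ene-1,4-dicarboxylate (ring configuration as in 26; C5 epimers) | COC(=O)[C@@H]1C=C(CCCCCCCCCCCCCCCC)[C@@H](C(=O)OC)[C@H](CC(=O)CCCCCCCCCCCCCCCC)[C@@H]1C(CC(=O)OC)B2OC(C)(C)C(C)(C)O2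
F5 | step 17 | dimethyl 2-hexadecyl-5-(1-hydroxy-3-methoxy-3-oxopropyl)-6-(2-oxooctadecyl)cyclohex-2-ene-1,4-dicarboxylate (ring configuration as in 26; C5 epimers) | COC(=O)[C@@H]1C=C(CCCCCCCCCCCCCCCC)[C@@H](C(=O)OC)[C@H](CC(=O)CCCCCCCCCCCCCCCC)[C@@H]1C(O)CC(=O)OC
F6 | step 13 | acyclic triene triester: C5 silyl ether, C7 dioxolane, (E,Z,E)-triene C4a=C4–C3=C2–C1=C8a with methyl esters on C4 and C1 and hexadecyl on C2 | COC(=O)C[C@@H](O[Si](C)(C)C(C)(C)C)/C=C(C(=O)OC)/C=C(CCCCCCCCCCCCCCCC)\C(C(=O)OC)=C\CC1(CCCCCCCCCCCCCCCC)OCCO1
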